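**Plan**
1. Retrosynthesis: cut first the formyl C–C bond at the last free arene carbon; then, together, the bornane C1–C7 bond, the C2–O(aryl) bond and the ArCH2–C6 bond, which leads back to (1R,5R)-(+)-α-pinene and an o-quinone methide; finally the aminomethyl trigger, the O-protecting groups and the isovaleryl C–C bond, back to phloroglucinol.
2. Forward: the arene is built first (acylation, oxygen differentiation, Mannich base). Then, in one flask, a temporary dihydropyran ring forms by [4+2] addition to pinene, the cyclopentane C1–C6–C5–C4–C7 forms by 1,2-shift of the CMe2 bridge, and the oxepane closes by return of the phenolic oxygen. Debenzylation and formylation finish the route.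
3. Enabling feature: in the 1,7,7-trimethylbicyclo[2.2.1]heptane unit the endo O at C2 and the endo CH2Ar at C6 both flank the methylated bridgehead C1. This is the pattern left when an electrophile adds to C3 of α-pinene anti to the CMe2 bridge and that bridge moves from C1 to C2.
4. Stereochemistry: the pinene bridgeheads are bought; C6 follows from attack anti to the CMe2 bridge; C1 and C2 follow from the stereospecific anti shift and endo return of oxygen.
5. Helpers: benzyl ethers on both oxygens ortho to the ketone leave only the para oxygen able to close the ring (removed in step 7); the NMe2 group is the quinone-methide trigger (lost in step 6).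

Key step: step 6

Remark on numbering: terpenoid carbons are numbered as in bornane after the shift (C1 methylated bridgehead, C2 O-bearing, C4 other bridgehead, C6 CH2Ar-bearing, C7 CMe2) and as in pinane before it; (+)-α-pinene is taken as (1R,5R).

**Step 1**
Reactants: 1 phloroglucinol; 2 3-methylbutanoyl chloride
Product: 3 3-methyl-1-(2,4,6-trihydroxyphenyl)butan-1-one
Conditions: AlCl3 (3 equiv), CH2Cl2/MeNO2, 0 °C → rt; aq HCl work-up
Reagents that add atoms: none
Why: Friedel–Crafts C-acylation of the very electron-rich arene; the acyl group introduced deactivates the ring and binds AlCl3, so a single acylation is expected.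

**Step 2**
Reactants: 3 3-methyl-1-(2,4,6-trihydroxyphenyl)butan-1-one
Product: 4 1-[2,6-dihydroxy-4-(methoxymethoxy)phenyl]-3-methylbutan-1-one
Conditions: MOMCl (1.05 equiv), K2CO3 (1.1 equiv), acetone, 0 °C → rt
Reagents that add atoms: chloromethyl methyl ether, COCCl
Why: Williamson-type O-alkylation under weak base; the 4-OH (para to the ketone) is the most acidic hydroxyl and the only one not hydrogen-bonded to the carbonyl, so one equivalent of MOMCl should mark it selectively as the oxygen that later closes the oxepane.

**Step 3**
Reactants: 4 1-[2,6-dihydroxy-4-(methoxymethoxy)phenyl]-3-methylbutan-1-one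
Product: 5 1-[2,6-bis(benzyloxy)-4-(methoxymethoxy)phenyl]-3-methylbutan-1-one
Conditions: BnBr (2.5 equiv), K2CO3 (3 equiv), DMF, 60 °C
Reagents that add atoms: benzyl bromide, BrCc1ccccc1
Why: Williamson O-benzylation of the two chelated ortho hydroxyls under forcing conditions in a dipolar aprotic solvent that favours O- over C-alkylation; the benzyl groups are the blocking groups for the key step and should withstand Lewis acid at low temperature.

**Step 4**
Reactants: 5 1-[2,6-bis(benzyloxy)-4-(methoxymethoxy)phenyl]-3-methylbutan-1-one
Product: 6 1-[2,6-bis(benzyloxy)-4-hydroxyphenyl]-3-methylbutan-1-one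
Conditions: TsOH·H2O (0.1 equiv), MeOH, 50 °C
Reagents that add atoms: none
Why: Acid-catalysed transacetalisation of the aryl MOM ether to dimethoxymethane releases the para phenol, while the benzyl ethers and the ketone are inert.

**Step 5**
Reactants: 6 1-[2,6-bis(benzyloxy)-4-hydroxyphenyl]-3-methylbutan-1-one
Product: 7 1-{2,6-bis(benzyloxy)-3-[(dimethylamino)methyl]-4-hydroxyphenyl}-3-methylbutan-1-one
Conditions: [Me2N=CH2]I (1.05 equiv), K2CO3 (1.2 equiv), CH2Cl2, 0 °C → rt
Reagents that add atoms: N,N-dimethylmethyleneiminium iodide, C=[N+](C)C.[I-]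
Why: Mannich aminomethylation ortho to the only free phenol (C3 and C5 are equivalent); one equivalent of the preformed iminium salt should stop at mono-substitution because the new amine hydrogen-bonds the phenol and lowers its nucleophilicity.

**Step 6**
Reactants: 7 1-{2,6-bis(benzyloxy)-3-[(dimethylamino)methyl]-4-hydroxyphenyl}-3-methylbutan-1-one; 8 (1R,5R)-(+)-α-pinene
Product: 11 bornane-fused benzoxepine bis(benzyl ether), via o-quinone methide 9 (not isolated), via pinane-fused chroman 10 (not isolated)
Conditions: 8 (10 equiv), PhMe, 120 °C (sealed tube); evaporate; BF3·OEt2 (0.2 equiv), CH2Cl2, −40 → 0 °C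
Reagents that add atoms: none
Why: Heating 7 expels Me2NH to give o-quinone methide 9, whose methylene and only free ortho oxygen (the one para to the ketone; the other flanking oxygen is benzylated) add across C2=C3 of 8 in an inverse-demand hetero-Diels–Alder reaction (closest precedent: o-quinone methide/terpene cycloadditions), CH2 to the less substituted C3 and O to C2, both from the face opposite the CMe2 bridge, which fixes the future C6 stereocenter and gives the temporary pyran ring of 10. BF3 then ionises the tertiary C2–O bond of 10 with participation of the strained C1–C6 bond that lies antiperiplanar to it (the CH2 bridge C1–C7, which would lead to a fenchane, is not aligned), so the CMe2 bridge migrates from C1 to C2 in a Wagner–Meerwein shift of the pinanyl-to-bornyl type known from α-pinene hydrochloride → bornyl chloride and from the bromination of α-pinene to 2,6-dibromobornane; this contracts the six-membered carbocycle to the cyclopentane C1–C6–C5–C4–C7 of the bornane and releases the cyclobutane strain. The phenolic oxygen, held under the endo face by the CH2 tether, returns to the new secondary cation anti to the migrated bridge (ion-pair collapse, seven-membered ring closure), so the oxepane closes with the C2–O bond endo. Stereocontrol: C6 by the facial approach to the alkene, quaternary C1 by inversion at the migration terminus inside the rigid bicycle, C2 by anti (endo) capture, C4 carried over unchanged from the pinene bridgehead. The selectivities needed are the choice of phenolic oxygen (secured by the benzyl block), the CH2→C3/O→C2 orientation (secured by tertiary cation character at C2) and alkyl shift over cyclobutane fragmentation or 1,2-hydride shift (favoured by the aligned σ-bond, the non-polar medium, low temperature and the tethered nucleophile).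

**Step 7**
Reactants: 11 bornane-fused benzoxepine bis(benzyl ether)
Product: 12 bornane-fused 6,8-dihydroxy-7-(3-methylbutanoyl)-2,3,4,5-tetrahydro-1-benzoxepine
Conditions: H2 (1 atm), Pd/C (10%), EtOAc/MeOH, rt
Reagents that add atoms: none
Why: Hydrogenolysis of the two benzyl aryl ethers over Pd/C; the hindered aryl ketone, the non-benzylic bornyl ether and all four stereocenters should not be affected.

**Step 8**
Reactants: 12 bornane-fused 6,8-dihydroxy-7-(3-methylbutanoyl)-2,3,4,5-tetrahydro-1-benzoxepine
Product: 14 target aldehyde CNP0246493.1, via aryl iminium chloride 13 (not isolated)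
Conditions: [Me2N=CHCl]Cl (1.5 equiv), MeCN, 0 °C → rt; then H2O, 50 °C
Reagents that add atoms: (chloromethylene)dimethyliminium chloride, ClC=[N+](C)C.[Cl-]; water, O
Why: Vilsmeier–Haack formylation (electrophilic aromatic substitution) at the only unsubstituted ring carbon, which is ortho/para to three oxygens, followed by hydrolysis of iminium 13; the endo bornyl ether should be slow to ionise because the only antiperiplanar σ-bond (C1–C7) would have to rebuild the strained cyclobutane.

**Compound list**
1 | phloroglucinol (benzene-1,3,5-triol) | Oc1cc(O)cc(O)c1 | starting material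
2 | 3-methylbutanoyl chloride (isovaleryl chloride) | CC(C)CC(Cl)=O | starting material
3 | 3-methyl-1-(2,4,6-trihydroxyphenyl)butan-1-one | CC(C)CC(=O)c1c(O)cc(O)cc1O | intermediate
4 | 1-[2,6-dihydroxy-4-(methoxymethoxy)phenyl]-3-methylbutan-1-one | CC(C)CC(=O)c1c(O)cc(OCOC)cc1O | intermediate
5 | 1-[2,6-bis(benzyloxy)-4-(methoxymethoxy)phenyl]-3-methylbutan-1-one | CC(C)CC(=O)c1c(OCc2ccccc2)cc(OCOC)cc1OCc1ccccc1 | intermediate
6 | 1-[2,6-bis(benzyloxy)-4-hydroxyphenyl]-3-methylbutan-1-one | CC(C)CC(=O)c1c(OCc2ccccc2)cc(O)cc1OCc1ccccc1 | intermediate
7 | 1-{2,6-bis(benzyloxy)-3-[(dimethylamino)methyl]-4-hydroxyphenyl}-3-methylbutan-1-one | CC(C)CC(=O)c1c(OCc2ccccc2)cc(O)c(CN(C)C)c1OCc1ccccc1 | intermediate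
8 | (1R,5R)-(+)-α-pinene, (1R,5R)-2,6,6-trimethylbicyclo[3.1.1]hept-2-ene, high-ee grade | CC1=CC[C@@H]2C[C@H]1C2(C)C | starting material
9 | o-quinone methide, 3,5-bis(benzyloxy)-6-methylidene-4-(3-methylbutanoyl)cyclohexa-2,4-dien-1-one | CC(C)CC(=O)C1=C(OCc2ccccc2)C(=C)C(=O)C=C1OCc1ccccc1 | intermediate
10 | pinane-fused chroman: 5,7-bis(benzyloxy)-6-(3-methylbutanoyl)chroman whose C2–C3 bond is the C2–C3 bond of the (1R,5R)-pinene-derived 2,6,6-trimethylbicyclo[3.1.1]heptane; ring O on the methyl-bearing C2 and benzylic CH2 on C3, both on the face opposite the CMe2 bridge (cis fusion) | CC(C)CC(=O)c1c(OCc2ccccc2)cc3c(c1OCc1ccccc1)C[C@@H]1C[C@@H]2C[C@@H](C2(C)C)[C@]1(C)O3 | intermediate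
11 | bornane-fused benzoxepine bis(benzyl ether): 6,8-bis(benzyloxy)-7-(3-methylbutanoyl)-2,3,4,5-tetrahydro-1-benzoxepine whose C2, C3 and C4 are C2, C1 and C6 of a (1R,2S,4R,6S)-bornane (C2–O endo, C6–CH2 endo) | CC(C)CC(=O)c1c(OCc3ccccc3)cc2c(c1OCc1ccccc1)C[C@@H]1C[C@@H]3C[C@H](O2)[C@@]1(C)C3(C)C | intermediate
12 | the corresponding 6,8-dihydroxy compound (same (1R,2S,4R,6S)-bornane fusion, C9 unsubstituted) | CC(C)CC(=O)c1c(O)cc2c(c1O)C[C@@H]1C[C@@H]3C[C@H](O2)[C@@]1(C)C3(C)C | intermediate
13 | aryl iminium chloride: 12 carrying CH=NMe2(+) Cl(−) at C9 of the benzoxepine | CC(C)CC(=O)c1c(O)c(C=[N+](C)C)c2c(c1O)C[C@@H]1C[C@@H]3C[C@H](O2)[C@@]1(C)C3(C)C.[Cl-] | intermediate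
14 | CNP0246493.1: 6,8-dihydroxy-7-(3-methylbutanoyl)-2,3,4,5-tetrahydro-1-benzoxepine-9-carbaldehyde fused through C2/C3/C4 to C2/C1/C6 of (1R,2S,4R,6S)-bornane (C2–O endo, C6–CH2 endo) | CC(C)CC(=O)c1c(O)c(C=O)c2c(c1O)C[C@@H]1C[C@@H]3C[C@H](O2)[C@@]1(C)C3(C)C | target

**Totals**
Total step count: 8. Longest linear sequence: 8 steps (phloroglucinol to 14); 8 enters unchanged at step 6.

**Steps most likely to fail**

Step 6. Two processes threaten it. In the thermal stage the transient quinone methide may self-condense faster than it adds to the hindered trisubstituted alkene, or dimethylamine may be lost incompletely. In the acid stage the pinanyl cation may be diverted by cyclobutane fragmentation to p-menthadienes or by a 1,2-hydride shift before the alkyl shift. The fallback sets out from 6 and comes back at 11, replacing amine elimination and cycloaddition by an all-cationic alkylation at low temperature. Magnesium-mediated ortho-formylation of 6 (MgCl2, Et3N, (CH2O)n, MeCN, reflux) should give 2,4-bis(benzyloxy)-6-hydroxy-3-(3-methylbutanoyl)benzaldehyde F1. NaBH4 (MeOH, 0 °C) should reduce only the aldehyde, the ketone being shielded by two ortho benzyloxy groups, to 1-[2,6-bis(benzyloxy)-4-hydroxy-3-(hydroxymethyl)phenyl]-3-methylbutan-1-one F2. F2 and 8 (5 equiv) with BF3·OEt2 (1 equiv) and 4 Å molecular sieves in CH2Cl2 at −78 → −20 °C should then give 11: the ionised benzylic alcohol adds to C3 of pinene anti to the CMe2 bridge, and the pinanyl cation shifts and is captured by the phenol without a neutral chroman having to be re-ionised and without a free quinone methide building up.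

Step 2. The mono-protection may lose selectivity through over-alkylation of the chelated hydroxyls or C-alkylation of the ambident phloroglucinol anion. The fallback sets out from 3 and comes back at 6, differentiating the oxygens by steric silylation instead of acidity-controlled alkylation. TIPSCl and imidazole (DMF, 0 °C) should silylate only the unhindered, non-chelated para hydroxyl to give 1-[2,6-dihydroxy-4-(triisopropylsilyloxy)phenyl]-3-methylbutan-1-one F3. Mitsunobu benzylation (BnOH, PPh3, DIAD, THF) under neutral conditions should give 1-[2,6-bis(benzyloxy)-4-(triisopropylsilyloxy)phenyl]-3-methylbutan-1-one F4. TBAF (THF, 0 °C) then frees the para phenol 6.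

Step 8. The iminium salt may attack the phenolic oxygens while C-substitution at the acyl-deactivated ring stays slow, or the bornyl ether may ionise during the warm acidic hydrolysis. The fallback sets out from 12 and arrives at 14 by a base-mediated, chelation-directed route instead of an acidic electrophilic substitution: MgCl2, Et3N and paraformaldehyde in MeCN at reflux, in which the magnesium phenoxide delivers formaldehyde to the ortho carbon and a second formaldehyde oxidises the benzylic alkoxide. This fallback makes no new compound (F0).

**Further compounds**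
F1 | step 6 | 2,4-bis(benzyloxy)-6-hydroxy-3-(3-methylbutanoyl)benzaldehyde | CC(C)CC(=O)c1c(OCc2ccccc2)cc(O)c(C=O)c1OCc1ccccc1
F2 | step 6 | 1-[2,6-bis(benzyloxy)-4-hydroxy-3-(hydroxymethyl)phenyl]-3-methylbutan-1-one | CC(C)CC(=O)c1c(OCc2ccccc2)cc(O)c(CO)c1OCc1ccccc1
F3 | step 2 | 1-[2,6-dihydroxy-4-(triisopropylsilyloxy)phenyl]-3-methylbutan-1-one | CC(C)CC(=O)c1c(O)cc(O[Si](C(C)C)(C(C)C)C(C)C)cc1O
F4 | step 2 | 1-[2,6-bis(benzyloxy)-4-(triisopropylsilyloxy)phenyl]-3-methylbutan-1-one | CC(C)CC(=O)c1c(OCc2ccccc2)cc(O[Si](C(C)C)(C(C)C)C(C)C)cc1OCc1ccccc1
F0 | step 8 | none | none
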